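(The earlier runs and the new flask were computed with constants of no real substance, noise included.)

At early times Z runs ahead of G: winter holds 17.6% of Z against 2.4% of G at 10.0 min, so I read D going to Z and Z going on to G. Later D, Z and G stop adding up. At 120 min the shortfall S is 25.7% in winter and 14.3% in summer, the run with more J.

in all of them: D 0.40 M; X 0.2 mol%

| charge | Q | J | remark | time |
|---|---|---|---|---|
| winter | 1 equiv | 1.1 mol% | run made earlier |  |
| summer | 1 equiv | 4.2 mol% | run made earlier |  |
| alder | 1.00 equiv | 1.6 mol% |  | 2.0 h |
| larch | 1.00 equiv | 4.8 mol% |  | 2.0 h |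

| run | time / min | G / % | D / % | Z / % |
|---|---|---|---|---|
| winter | 10.0 | 2.4 | 76.2 | 17.6 |
| winter | 15.0 | 7.0 | 68.2 | 22.2 |
| winter | 20.0 | 10.4 | 62.9 | 23.9 |
| winter | 30.0 | 16.1 | 51.1 | 28.1 |
| winter | 50.0 | 25.8 | 36.7 | 24.2 |
| winter | 80.0 | 39.2 | 22.7 | 18.2 |
| winter | 120 | 49.8 | 12.6 | 11.9 |
| summer | 6.00 | 3.8 | 84.8 | 10.6 |
| summer | 20.0 | 21.8 | 61.3 | 14.4 |
| summer | 30.0 | 34.1 | 49.0 | 13.6 |
| summer | 50.0 | 50.4 | 30.8 | 12.1 |
| summer | 80.0 | 64.3 | 17.2 | 8.8 |
| summer | 90.0 | 68.4 | 14.1 | 6.4 |
| summer | 120 | 72.9 | 8.6 | 4.2 |

(readings scatter by 1 percentage point)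

* which of these there is most of at the end, counted by the D in it, alder (Z / D / G)
* which of these there is most of at the end, counted by the D in it, larch (Z / D / G)
* amount of the one of these that there is most of at the end, in percent of the D charged, alder
* amount of the one of these that there is most of at the end, in percent of the D charged, larch

- the analysis behind the earlier runs scatters by 1 percentage point, standard deviation

I take G to grow as [J][Q][Z] and S as [Z], with the fraction of Q left equal to one minus G. In the ratio [Z] and time cancel, so −ln(1−G)/S is a constant of the flask, proportional to [J]. Winter gives 2.68 and summer 9.13. Scaled to alder's J these become 3.90 and 3.48, and their mean 3.69 is my race number N, the selectivity factor between G and S at full Q.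

With C = G + S, G = C + ln(1−G)/N. Taking D plus Z linear in the reciprocal of J between the runs gives alder 80.5% for C. Holding Q full gives a first answer of 63.3%.

What must be known well? [D], Q, X and the time stand as in both runs, so they cancel. One point of error in C moves G by 0.575 of a point, and going from the mean N to either scaled N moves it by 0.89 percentage points.

Putting the first answer back gives 53.3%, and the mean of the two gives 56.8% for alder. Larch, with N 11.1 and C 87.7%, gives 74.6%.

The forecast, holding that “Z also leaks to something unseen, first order and independent of J”, names G in alder at 56% and G in larch at 75%.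

The flasks give G at 56.9% in alder and G at 75.3% in larch.

    Q + J + Z → J + G (k = 1000 M⁻² h⁻¹)
    Z → E (k = 0.660 h⁻¹)
    D + X ⇌ X + Z (K = 1.50, k = 2100 M⁻¹ h⁻¹)

The shortfall is E, and alder's 21.7% with its Q left puts N at 3.88. The neighbour is alder with 4 mol% of J. Scaling my N gives 9.22, and its simulated D and Z give C = 86.2%. The same rounds run from 77.8% through 69.9% to 71.7%. That flask holds 72.8% of G.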